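Locants: eudesmane numbering is used for the bicyclic and the ten-membered-ring compounds (oxygen on C6, the three-carbon side chain on C7, C14 = methyl on C10, C15 = methyl on C4, β = the face of C14). Farnesane numbering is used for the open-chain compounds 1–7.

## The problem

The target 21 is a eudesm-3-ene, a trans-fused decalin. Ring A (C1–C5, C10) holds the C3=C4 alkene with methyl C15 on C4; ring B (C5–C10) holds an axial 6β p-coumarate, an equatorial 7β isopropyl group and the quaternary C10 with its β methyl C14. Four stereocentres (C5, C6, C7, C10) must be set, three of them contiguous and one quaternary. C7 is the natural control element: an equatorial isopropyl group decides which chair-like folding closes the rings and so dictates C5 and C10. The finished skeleton then controls C6, because C14 shields the β face of a C6 carbonyl and hydride must enter from the α face. The 6β oxygen is the awkward position: it is axial, 1,3-diaxial to C14, flanked by the isopropyl group and peri to C15, so it is slow to acylate and poorly suited to displacement with inversion. The p-coumarate (free phenol, conjugate acceptor, cleavable ester) will not survive hydride, strong base or hydrogenation and must come last. The C3=C4 alkene can be moved by acid towards C4=C15 or C4=C5 and lies β,γ to any C6 carbonyl. The enabling feature is the C5–C10 bond: it joins the methyl-bearing C10 to C5, which is allylic to C3=C4. This is the pattern left when the C4=C5 alkene of a cyclodeca-1(10),4-diene captures a C10 cation across the ring and the C4 cation loses H3, and the fifteen carbons of that ring are those of farnesol.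

## Retrosynthesis

**Acyl–oxygen bond at C6 (21 ⇒ 20 ⇒ 14 + 19).** The ester is cut first, so that the phenol, the cinnamate alkene and the ester never meet the acid, hydride or hydrogenation steps. The phenol is masked as a silyl ether (20), removable with buffered fluoride without touching the ester. The acyl donor is acid chloride 19, made from p-coumaric acid 15 and silyl chloride 16 through the bis-silyl compound 17 and acid 18. The alternative of bringing in the acid as a nucleophile with inversion at C6 is not chosen, because the β face of C6 is blocked by C14. The forward reaction must acylate a very hindered axial alcohol (14) with retention.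

**C6–H bond (14 ⇒ 13 ⇒ 12 ⇒ 11).** No skeletal bond is cut; the 6β configuration is traced to ketone 13 and from there to the 6α-alcohol 12 and its acetate 11. This detour is accepted because the ring-forming step needs the oxygen equatorial (6α), whereas the target has it axial. The forward reduction must deliver hydride to the α face only, which the angular methyl C14 secures. The oxidation must leave the β,γ-unsaturated ketone unconjugated.

**C5–C10 bond (11 ⇒ 10), the key cut.** Breaking this one bond turns both six-membered rings into the ten-membered (1(10)E,4E)-diene 10. The precursor loses two rings and two stereocentres (C5, C10) and keeps only C6 and C7. Against cuts that build ring A or ring B onto an existing ring, this one needs no quaternary centre to be made by intermolecular chemistry. The forward reaction must protonate C1=C10 and not C4=C5, fold through the crossed chair–chair conformer, and end by losing H3. An acetate is chosen on O6 instead of an ether because it resists ionisation of the allylic C6–O bond and deactivates C4=C5 towards the proton.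

**Spectator adjustments on the ten-membered ring (10 ⇒ 9 ⇒ 8).** The isopropyl group is traced to an isopropenyl group (9), which must be reduced before the acid step because a third alkene would compete for the proton. The acetate is traced to the racemic trans alcohol 8. A lipase transesterification is chosen because it resolves 8 and installs the acetyl group in one operation. The forward reactions must hydrogenate a 1,1-disubstituted alkene beside two trisubstituted ones and distinguish the enantiomers of a hindered secondary alcohol.

**C6–C7 bond (8 ⇒ 6, through 7).** Cutting the bond between the carbinol carbon and the side-chain-bearing carbon opens the ring to 12-bromofarnesal 6. The allylchromium species 7 attacks the aldehyde through its γ carbon and creates the isopropenyl group at the same time. Other ring bonds are sp3–sp3 or alkenyl bonds with no such natural polarity. The precursor is acyclic and achiral with both (E) alkenes already in place. The forward reaction must close a ten-membered ring at high dilution and give the anti (trans) product.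

**Functional-group work on the chain (6 ⇒ 5 ⇒ 4 ⇒ 3 ⇒ 2 ⇒ 1).** The aldehyde comes from alcohol 5, the bromide from allylic alcohol 3, and the C12 oxygen from allylic oxidation of the terminal (E)-methyl group of farnesyl acetate 2, made from farnesol 1. The acetate keeps the two primary allylic alcohols apart. No carbon–carbon bond is made in this part.

## Roads not taken

**Alternative 1:** The cut removes C7 from ring B: C6–C7 and C7–C8 are broken to leave the trans-hydrindenone A1 (ring A plus a cyclopentanone made of C5, C6, C8, C9 and C10) and 1-diazo-2-methylpropane A2. In the forward step Sc(OTf)3 would activate the C6 carbonyl of A1, A2 would add, and C8 would migrate with loss of N2 to give eudesm-3-en-6-one A3, the same compound as ketone 13.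
- Merits: it arrives directly at the ketone from which the 6β-alcohol is made, so it needs no 6α-acetate, no deacylation and no oxidation. It cannot misplace the ring A alkene, and C7 settles thermodynamically with the isopropyl group equatorial. In these respects it is better than the chosen plan.
- Weak points: A1 already contains the quaternary C10, the trans fusion and the C3=C4 alkene, and would need an enantioselective synthesis of its own. Its C5 hydrogen is α to the carbonyl and allylic, and hydrindan-1-ones usually prefer the cis fusion, so C5 is at risk before the expansion. Migration of C8 over the more substituted C5 is expected but not assured. A2 is a non-stabilised diazoalkane that must be made and used cold.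
- Comparison: against the shorter endgame of this road, the chosen plan creates C5 and C10 in its ring-forming step from a ring compound that comes from one commercial C15 chain. The price is the redox detour at C6 and the uncertain site of proton loss.

**Alternative 2:** The cut is C9–C10, which opens ring B and lets ring A become aromatic: the precursor is the phenol tosylate A4, a 2,4-dimethylphenol carrying the C6–C9 chain on the carbon between the two methyl-bearing carbons. In the forward step KOt-Bu would form the phenoxide, whose para carbon C10 displaces the C9 tosylate and gives the cross-conjugated dienone A5 with C10 quaternary.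
- Merits: the quaternary centre is made by a robust intramolecular C-alkylation, the aromatic starting material is cheap, and the 6β oxygen is carried in its final configuration from the start. No inversion at C6 is needed, which is a real advantage over the chosen plan.
- Weak points: A5 is far from the target in oxidation pattern. The C3 carbonyl must be removed, C1=C2 saturated, and C4=C5 moved to C3=C4 while C5 is created as the α-hydrogen epimer next to the bulky 6β substituent; the key step solves none of this. The C6 oxygen is benzylic in A4 and allylic in A5, so each of these operations invites its loss. The C6 and C7 stereocentres of A4 need separate asymmetric chemistry, and O-alkylation competes with C-alkylation.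
- Comparison: the chosen plan pays for its C6 inversion with three steps, but its ring-forming step leaves ring A at the correct oxidation level and sets C5 in that same step, not in a late reduction.

**Alternative 3:** The cuts are C1–C2 and C5–C10: the precursor is the acyclic trienal A6, a 1,7,9-decatriene whose dienophile is a 2-substituted acrolein (the formyl carbon is the future C14) and whose diene is C2=C3–C4(C15)=C5. In the forward step Me2AlCl binds the formyl group and the intramolecular Diels–Alder reaction closes rings A and B to give the aldehyde A7.
- Merits: the pericyclic mechanism fixes the alkene at C3=C4 without regiochemical doubt, which no cationic termination can promise. C5 and C10 are set together, and Lewis acid activation allows low temperature.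
- Weak points: C14 emerges as a neopentyl aldehyde on a quaternary carbon and must be reduced to methyl under forcing conditions or over several steps. A7 has the 6α configuration, so the same inversion sequence as in the chosen route follows. The trans fusion depends on an endo/exo preference that is often modest for such trienes. A6 has two stereocentres, an (E)-diene and a polymerisable acrolein, and needs a long linear synthesis.
- Comparison: the chosen plan shares the C6 inversion and lacks the regiochemical certainty of the cycloaddition. In return C14 is a methyl group from the start, and the cyclisation substrate comes from farnesol in eight steps.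

Key step: step 9

Assumption: the lipase in step 7 is taken to acetylate the (6R,7S) enantiomer of 8, as the empirical size rule for secondary alcohols predicts with C7 as the large flank; if the preference is the reverse, the same enantiomer is recovered as the unreacted alcohol and acetylated with Ac2O and DMAP to give 9.

## Route

Step 1
Reactants: 1 (2E,6E)-farnesol
Product: 2 (2E,6E)-farnesyl acetate
Conditions: Ac2O, pyridine, DMAP (cat.), CH2Cl2, 0 °C to rt
Reagents that add atoms: acetic anhydride, CC(=O)OC(C)=O
Why: DMAP-catalysed O-acetylation of a primary allylic alcohol; the acetate distinguishes C1 from the oxygen that is introduced at C12 and deactivates the C2=C3 alkene towards the next oxidation.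

Step 2
Reactants: 2 (2E,6E)-farnesyl acetate
Product: 3 (2E,6E,10E)-12-hydroxyfarnesyl acetate
Conditions: SeO2 (cat.), t-BuOOH, salicylic acid (cat.), CH2Cl2, rt
Reagents that add atoms: tert-butyl hydroperoxide, CC(C)(C)OO; selenium dioxide, O=[Se]=O
Why: Selenium dioxide allylic oxidation (ene reaction, then [2,3]-sigmatropic shift) attacks the most electron-rich and least hindered trisubstituted alkene, the terminal one, at its (E)-methyl group and keeps the (E) geometry.

Step 3
Reactants: 3 (2E,6E,10E)-12-hydroxyfarnesyl acetate
Product: 4 (2E,6E,10E)-12-bromofarnesyl acetate
Conditions: CBr4, PPh3, CH2Cl2, 0 °C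
Reagents that add atoms: carbon tetrabromide, BrC(Br)(Br)Br
Why: Appel reaction: bromide displaces the alkoxyphosphonium group at the primary allylic carbon in an SN2 sense, without allylic transposition and without touching the acetate.

Step 4
Reactants: 4 (2E,6E,10E)-12-bromofarnesyl acetate
Product: 5 (2E,6E,10E)-12-bromofarnesol
Conditions: i-Bu2AlH, CH2Cl2, −78 °C; then aq. potassium sodium tartrate
Reagents that add atoms: none
Why: Reductive cleavage of the acetate by the aluminium hydride at −78 °C, where a primary allylic bromide is not reduced; alkoxide-based deacetylation is avoided because it would substitute the bromide.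

Step 5
Reactants: 5 (2E,6E,10E)-12-bromofarnesol
Product: 6 (2E,6E,10E)-12-bromofarnesal
Conditions: Dess–Martin periodinane, NaHCO3, CH2Cl2, 0 °C to rt
Reagents that add atoms: none
Why: Dess–Martin oxidation of a primary allylic alcohol to the enal under buffered, non-nucleophilic conditions; the (2E) geometry and the allylic bromide are retained.

Step 6
Reactants: 6 (2E,6E,10E)-12-bromofarnesal
Product: 8 rac-(6R*,7S*)-germacra-1(10)E,4E,11-trien-6-ol (6-OH trans to 7-isopropenyl), via allylchromium dichloride 7 (not isolated)
Conditions: CrCl2 (excess), THF, slow addition of 6 (high dilution), rt; then H2O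
Reagents that add atoms: none
Why: Nozaki–Hiyama–Kishi allylation: CrCl2 (divalent chromium) reduces the allylic bromide to the allylchromium species 7 (trivalent chromium), which adds through its γ carbon to the aldehyde in a chair-like Zimmerman–Traxler transition state. The (E)-allyl unit places the chain equatorial, so the anti product results, with the hydroxyl trans to the isopropenyl group on the ring; this chromium-mediated closure of ten-membered germacrane rings from 12-halofarnesal derivatives is a known reaction type. High dilution favours ring closure over intermolecular allylation.

Step 7
Reactants: 8 rac-(6R*,7S*)-germacra-1(10)E,4E,11-trien-6-ol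
Product: 9 (6R,7S)-germacra-1(10)E,4E,11-trien-6-yl acetate
Conditions: Burkholderia cepacia lipase (immobilised), vinyl acetate, t-BuOMe, 35 °C, to about half conversion
Reagents that add atoms: vinyl acetate, C=COC(C)=O
Why: Lipase-catalysed kinetic resolution by irreversible transesterification, a standard method for trans-2-alkylcycloalkanols of the menthol and isopulegol type. Only the enantiomer whose larger flank (C7) fits the large pocket of the enzyme is acylated, so 9 is formed as a single enantiomer that already carries the acetyl group needed for the key step.

Step 8
Reactants: 9 (6R,7S)-germacra-1(10)E,4E,11-trien-6-yl acetate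
Product: 10 (6S,7S)-germacra-1(10)E,4E-dien-6-yl acetate (same spatial arrangement as 9; the C6 descriptor changes with the side chain)
Conditions: H2 (1 atm), RhCl(PPh3)3 (cat.), toluene, rt
Reagents that add atoms: none
Why: Homogeneous hydrogenation with RhCl(PPh3)3 discriminates by substitution: the 1,1-disubstituted isopropenyl alkene is reduced while the two trisubstituted ring alkenes and the allylic C–O bond are left alone.

Step 9
Reactants: 10 (6S,7S)-germacra-1(10)E,4E-dien-6-yl acetate
Product: 11 (5R,6S,7S,10R)-eudesm-3-en-6-yl acetate (6α-acetoxy, 5α-H, 7β-isopropyl, 10β-methyl)
Conditions: TsOH·H2O (0.2 equiv), CH2Cl2, 0 °C to rt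
Reagents that add atoms: none
Why: TsOH protonates the strained, more electron-rich C1=C10 alkene at C1 (Markovnikov; C4=C5 is deactivated by the allylic acetoxy group), the tertiary C10 cation is captured across the ring by C5 of the C4=C5 alkene to form C5–C10, and the resulting tertiary C4 cation loses H3 to give the C3=C4 alkene. The closest known reaction type is the acid-induced transannular cyclisation of (E,E)-germacra-1(10),4-dienes to trans-eudesmanes, including that of 6-acyloxy germacranolides such as costunolide, which have the same 6α-oxygen/7β-carbon pattern. The one new bond closes both rings: ring A in a 6-endo mode with respect to the C4=C5 alkene (C4 and C5 both lie in ring A and the charge develops on the ring atom C4), ring B in a 6-exo mode (C4 stays outside ring B). C10 is set by the reacting conformer: with the C7 isopropyl and C6 acetoxy groups pseudoequatorial and H6 in the C4=C5 plane to avoid A(1,3) strain with C15, the two alkenes are crossed with C14 and C15 on the same face, and the chair–chair transition state delivers the 10β-methyl group. C5 follows from the same folding and the (E) geometry of C4=C5, which places H5 on the face opposite to C14 (5α-H, trans fusion). Three selectivities are needed: protonation of C1=C10 and not C4=C5, secured by the inductive effect of the acetate; no ionisation of the allylic C6–O bond, secured by using an ester and not an ether or a free alcohol; and proton loss from C3 and not from C15 or C5. For the last, the sulfonic acid is left in contact long enough to reprotonate any exocyclic alkene and drain the mixture to the trisubstituted ring alkene, while the 6α-acetoxy group disfavours the C4=C5 isomer through allylic strain with C15 and disfavours a hydride shift to C5 inductively.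

Step 10
Reactants: 11 (5R,6S,7S,10R)-eudesm-3-en-6-yl acetate
Product: 12 (5R,6S,7S,10R)-eudesm-3-en-6-ol (6α-alcohol)
Conditions: K2CO3, MeOH, 40 °C
Reagents that add atoms: none
Why: Base-catalysed transesterification with methanol removes the equatorial acetate; no stereocentre and no alkene is affected.

Step 11
Reactants: 12 (5R,6S,7S,10R)-eudesm-3-en-6-ol
Product: 13 (5R,7S,10R)-eudesm-3-en-6-one
Conditions: Dess–Martin periodinane, NaHCO3, CH2Cl2, 0 °C
Reagents that add atoms: none
Why: Dess–Martin oxidation under bicarbonate buffer is close to neutral, so the β,γ-unsaturated ketone should form without migration of C3=C4 into conjugation and without epimerisation at C5 or C7; the ketone is used at once.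

Step 12
Reactants: 13 (5R,7S,10R)-eudesm-3-en-6-one
Product: 14 (5R,6R,7S,10R)-eudesm-3-en-6-ol (6β-alcohol)
Conditions: LiBH(s-Bu)3, THF, −78 °C; then H2O
Reagents that add atoms: none
Why: Diastereoselective ketone reduction with a bulky borohydride: the axial trajectory on the β face is blocked by the 1,3-diaxial methyl C14, so hydride enters equatorially from the α face and gives the axial 6β-alcohol (6R), as in the reduction of 6-oxo steroids. The low temperature keeps the doubly activated C5–H from being removed.

Step 13
Reactants: 15 p-coumaric acid; 16 tert-butyldimethylsilyl chloride
Product: 18 (E)-4-(tert-butyldimethylsilyloxy)cinnamic acid, via bis-silylated coumarate 17 (not isolated)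
Conditions: TBSCl (2.3 equiv), imidazole, DMF, rt; then AcOH, THF, H2O, rt
Reagents that add atoms: tert-butyldimethylsilyl chloride (16), CC(C)(C)[Si](C)(C)Cl
Why: Imidazole-promoted silylation of phenol and acid, followed by selective hydrolysis of the silyl ester, which is far more labile than the aryl silyl ether in dilute acetic acid.

Step 14
Reactants: 18 (E)-4-(tert-butyldimethylsilyloxy)cinnamic acid
Product: 19 (E)-4-(tert-butyldimethylsilyloxy)cinnamoyl chloride
Conditions: (COCl)2, DMF (cat.), CH2Cl2, 0 °C to rt
Reagents that add atoms: oxalyl chloride, O=C(Cl)C(=O)Cl
Why: Acid chloride formation through the chloroiminium ion generated from DMF; the aryl silyl ether and the (E) alkene are untouched, and the crude chloride is used directly.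

Step 15
Reactants: 14 (5R,6R,7S,10R)-eudesm-3-en-6-ol; 19 (E)-4-(tert-butyldimethylsilyloxy)cinnamoyl chloride
Product: 20 (5R,6R,7S,10R)-eudesm-3-en-6-yl (E)-4-(tert-butyldimethylsilyloxy)cinnamate
Conditions: DMAP, Et3N, CH2Cl2, 0 °C to 40 °C
Reagents that add atoms: none
Why: DMAP-catalysed acylation through the N-acylpyridinium ion, the activation needed for an axial alcohol that is syn to C14 and flanked by the isopropyl group. O-Acylation does not touch the C6–O bond, so the 6β configuration is retained.

Step 16
Reactants: 20 (5R,6R,7S,10R)-eudesm-3-en-6-yl (E)-4-(tert-butyldimethylsilyloxy)cinnamate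
Product: 21 (5R,6R,7S,10R)-eudesm-3-en-6-yl (E)-4-hydroxycinnamate (CNP0220414.1)
Conditions: Bu4NF, AcOH, THF, 0 °C
Reagents that add atoms: none
Why: Fluoride-induced cleavage of the aryl silyl ether; acetic acid protonates the phenoxide as it forms, so the hindered cinnamate ester is neither cleaved nor isomerised.

## Compound list

1 | (2E,6E)-farnesol | CC(C)=CCC/C(C)=C/CC/C(C)=C/CO | starting material
2 | (2E,6E)-farnesyl acetate | CC(C)=CCC/C(C)=C/CC/C(C)=C/COC(C)=O | intermediate
3 | (2E,6E,10E)-12-hydroxyfarnesyl acetate | OC/C(C)=C/CC/C(C)=C/CC/C(C)=C/COC(C)=O | intermediate
4 | (2E,6E,10E)-12-bromofarnesyl acetate | BrC/C(C)=C/CC/C(C)=C/CC/C(C)=C/COC(C)=O | intermediate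
5 | (2E,6E,10E)-12-bromofarnesol | BrC/C(C)=C/CC/C(C)=C/CC/C(C)=C/CO | intermediate
6 | (2E,6E,10E)-12-bromofarnesal | BrC/C(C)=C/CC/C(C)=C/CC/C(C)=C/C=O | intermediate
7 | allylchromium dichloride derived from 6 (C12–CrCl2, trivalent chromium) | Cl[Cr](Cl)C/C(C)=C/CC/C(C)=C/CC/C(C)=C/C=O | intermediate (not isolated)
8 | rac-(6R*,7S*)-germacra-1(10)E,4E,11-trien-6-ol, 6-OH trans to 7-isopropenyl (racemate; the enantiomer that is carried on is drawn) | C=C(C)[C@@H]1CC/C(C)=C/CC/C(C)=C/[C@H]1O | intermediate
9 | (6R,7S)-germacra-1(10)E,4E,11-trien-6-yl acetate | C=C(C)[C@@H]1CC/C(C)=C/CC/C(C)=C/[C@H]1OC(C)=O | intermediate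
10 | (6S,7S)-germacra-1(10)E,4E-dien-6-yl acetate | CC(C)[C@@H]1CC/C(C)=C/CC/C(C)=C/[C@H]1OC(C)=O | intermediate
11 | (5R,6S,7S,10R)-eudesm-3-en-6-yl acetate (6α-acetoxy) | CC1=CCC[C@]2(C)CC[C@@H](C(C)C)[C@H](OC(C)=O)[C@@H]12 | intermediate
12 | (5R,6S,7S,10R)-eudesm-3-en-6-ol (6α-alcohol) | CC1=CCC[C@]2(C)CC[C@@H](C(C)C)[C@H](O)[C@@H]12 | intermediate
13 | (5R,7S,10R)-eudesm-3-en-6-one | CC1=CCC[C@]2(C)CC[C@@H](C(C)C)C(=O)[C@@H]12 | intermediate
14 | (5R,6R,7S,10R)-eudesm-3-en-6-ol (6β-alcohol) | CC1=CCC[C@]2(C)CC[C@@H](C(C)C)[C@@H](O)[C@@H]12 | intermediate
15 | p-coumaric acid, (E)-4-hydroxycinnamic acid | O=C(O)/C=C/c1ccc(O)cc1 | starting material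
16 | tert-butyldimethylsilyl chloride | CC(C)(C)[Si](C)(C)Cl | starting material
17 | tert-butyldimethylsilyl (E)-4-(tert-butyldimethylsilyloxy)cinnamate | CC(C)(C)[Si](C)(C)OC(=O)/C=C/c1ccc(O[Si](C)(C)C(C)(C)C)cc1 | intermediate (not isolated)
18 | (E)-4-(tert-butyldimethylsilyloxy)cinnamic acid | O=C(O)/C=C/c1ccc(O[Si](C)(C)C(C)(C)C)cc1 | intermediate
19 | (E)-4-(tert-butyldimethylsilyloxy)cinnamoyl chloride | O=C(Cl)/C=C/c1ccc(O[Si](C)(C)C(C)(C)C)cc1 | intermediate
20 | (5R,6R,7S,10R)-eudesm-3-en-6-yl (E)-4-(tert-butyldimethylsilyloxy)cinnamate | CC1=CCC[C@]2(C)CC[C@@H](C(C)C)[C@@H](OC(=O)/C=C/c3ccc(O[Si](C)(C)C(C)(C)C)cc3)[C@@H]12 | intermediate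
21 | (5R,6R,7S,10R)-eudesm-3-en-6-yl (E)-4-hydroxycinnamate, 6β-(p-coumaroyloxy)eudesm-3-ene | CC1=CCC[C@]2(C)CC[C@@H](C(C)C)[C@@H](OC(=O)/C=C/c3ccc(O)cc3)[C@@H]12 | target

## Step count and risks

Total: 16 steps. Longest linear sequence: 14 steps (steps 1–12, 15 and 16, from farnesol); steps 13 and 14 form the two-step side branch to the acyl donor.

Steps least certain to work:

**Step 9 (key step).** The most likely failure is proton loss from C15 instead of C3, giving the exocyclic alkene, if the acid does not equilibrate the alkene isomers before other processes set in. Such processes are capture of the C4 cation by tosylate or by the acetate carbonyl, and ionisation of the allylic acetate before cyclisation. The fallback sets out from 10 and returns at 11. Compound 10 is cyclised briefly under kinetic conditions, and the exocyclic isomer, 6α-acetoxyeudesm-4(15)-ene F1, is not discarded. It is isomerised in a separate metal-catalysed step (RhCl3·3H2O, EtOH, 70 °C), the known rhodium hydride addition–elimination that moves exocyclic methylene groups of methylenecyclohexanes into the ring, to give 11.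

**Step 6.** Intermolecular allylation may outrun closure of the strained ten-membered ring and give oligomers, and the ring may not allow the chair-like transition state, which would erode the anti selectivity. The fallback sets out from 6 and returns at 8. The stoichiometric chromium reaction is replaced by catalytic umpolung of a π-allylpalladium complex (Pd(PPh3)4, a zerovalent palladium complex, with Et2Zn in THF). The allylic bromide is ionised by palladium and passed on to zinc, so that the nucleophile is formed catalytically and kept at low standing concentration. This fallback makes no new compound.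

**Step 7.** The enzymatic acylation may be slow or poorly selective, because both flanks of the carbinol carbon are large. The fallback sets out from 8 and returns at 9 and replaces the kinetic resolution by a covalent one. Racemic 8 is esterified with (1S)-camphanic chloride (pyridine, DMAP). The diastereomeric esters are separated by chromatography or crystallisation, and the ester of the needed enantiomer, (6R,7S)-germacra-1(10)E,4E,11-trien-6-yl (1S,4R)-camphanate F2, is assigned by X-ray analysis. F2 is cleaved with KOH in MeOH to the single enantiomer (6R,7S)-germacra-1(10)E,4E,11-trien-6-ol F3, which is acetylated (Ac2O, pyridine, DMAP) to 9.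

**Step 11.** The C3=C4 alkene may migrate into conjugation with the new C6 carbonyl, or C5 may epimerise through the dienol, during oxidation or work-up. The fallback sets out from 12 and returns at 14 and avoids the ketone. A Mitsunobu inversion of 12 with 4-nitrobenzoic acid (PPh3, diisopropyl azodicarboxylate, toluene) would give 6β-(4-nitrobenzoyloxy)eudesm-3-ene F4, and methanolysis (K2CO3, MeOH) would give 14. The displacement has to pass C14 on the β face, so this is a reserve and not the first choice.

**Step 15.** Acylation of the axial, doubly flanked 6β-hydroxyl may be so slow that the acid chloride is consumed in side reactions first. The fallback sets out from 14 and returns at 20 and builds the cinnamate on the ester oxygen. Compound 14 is acylated with the small and reactive (diethoxyphosphoryl)acetic acid (dicyclohexylcarbodiimide, DMAP) to give 6β-[(diethoxyphosphoryl)acetoxy]eudesm-3-ene F5. A Horner–Wadsworth–Emmons reaction of F5 with commercial 4-(tert-butyldimethylsilyloxy)benzaldehyde (LiCl, 1,8-diazabicyclo[5.4.0]undec-7-ene, MeCN) then forms the (E)-alkene of 20.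

## Further compounds

F1 | step 9 | 6α-acetoxyeudesm-4(15)-ene (5α-H, 7β-isopropyl, 10β-methyl) | C=C1CCC[C@]2(C)CC[C@@H](C(C)C)[C@H](OC(C)=O)[C@@H]12
F0 | step 6 | none | none
F2 | step 7 | (6R,7S)-germacra-1(10)E,4E,11-trien-6-yl (1S,4R)-camphanate | C=C(C)[C@@H]1CC/C(C)=C/CC/C(C)=C/[C@H]1OC(=O)[C@@]12CC[C@@](C)(C(=O)O1)C2(C)C
F3 | step 7 | (6R,7S)-germacra-1(10)E,4E,11-trien-6-ol (single enantiomer of 8) | C=C(C)[C@@H]1CC/C(C)=C/CC/C(C)=C/[C@H]1O
F4 | step 11 | 6β-(4-nitrobenzoyloxy)eudesm-3-ene | CC1=CCC[C@]2(C)CC[C@@H](C(C)C)[C@@H](OC(=O)c3ccc(cc3)[N+](=O)[O-])[C@@H]12
F5 | step 15 | 6β-[(diethoxyphosphoryl)acetoxy]eudesm-3-ene | CC1=CCC[C@]2(C)CC[C@@H](C(C)C)[C@@H](OC(=O)CP(=O)(OCC)OCC)[C@@H]12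
A1 | alternative 1 | trans-fused 3a,7-dimethyl-2,3,3a,4,5,7a-hexahydro-1H-inden-1-one (angular methyl β, ring-fusion hydrogen α) | CC1=CCC[C@]2(C)CCC(=O)[C@@H]12
A2 | alternative 1 | 1-diazo-2-methylpropane | CC(C)C=[N+]=[N-]
A3 | alternative 1 | eudesm-3-en-6-one (identical with 13) | CC1=CCC[C@]2(C)CC[C@@H](C(C)C)C(=O)[C@@H]12
A4 | alternative 2 | 3-[1-(tert-butyldimethylsilyloxy)-2-isopropyl-4-(tosyloxy)butyl]-2,4-dimethylphenol with the C6 and C7 configuration of the target | Cc1c(O)ccc(C)c1[C@H](O[Si](C)(C)C(C)(C)C)[C@H](C(C)C)CCOS(=O)(=O)c1ccc(C)cc1
A5 | alternative 2 | 6β-(tert-butyldimethylsilyloxy)eudesma-1,4-dien-3-one | CC1=C2[C@H](O[Si](C)(C)C(C)(C)C)[C@H](C(C)C)CC[C@@]2(C)C=CC1=O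
A6 | alternative 3 | (7E)-6-(tert-butyldimethylsilyloxy)-8-methyl-2-methylidene-5-(propan-2-yl)deca-7,9-dienal | C=C(C=O)CC[C@@H](C(C)C)[C@H](O[Si](C)(C)C(C)(C)C)/C=C(\C)C=C
A7 | alternative 3 | 6α-(tert-butyldimethylsilyloxy)-14-oxoeudesm-3-ene | CC1=CCC[C@]2(C=O)CC[C@@H](C(C)C)[C@H](O[Si](C)(C)C(C)(C)C)[C@@H]12
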